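The runs were computed for substances that don't exist; the scatter is artificial.

The easy step is that each Sub lost is one Prd made and one Rgt spent on it, so the readings give both as fractions of the charge.

| flask | Sub | Rgt | Cat | time |
|---|---|---|---|---|
| summer | 200 mM | 200 mM | 10.0 mM |  |
| winter | 120 mM | 120 mM | 10.0 mM |  |
| spring | 300 mM | 200 mM | 10.0 mM |  |
| dawn | 200 mM | 200 mM | 40.0 mM | 51 min |

- summer run (time / min: [Sub] / mM): 3.9: 181.5; 12: 163.1; 23: 148.6; 36: 137.5; 51: 135.6
- winter run (time / min: [Sub] / mM): 3.9: 111.7; 12: 100.5; 23: 92.4; 36: 82.5; 51: 73.0
- spring run (time / min: [Sub] / mM): 3.9: 280.9; 12: 245.6; 23: 224.1; 36: 219.4; 51: 219.7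

(standard deviation of a reading: 2 mM)

1. reaction order in [Sub] at the outset, round the charge of the summer run, defined at two percent of the Sub turned into Prd (one fixed amount of Prd, the same in the runs compared)
2. reaction order in [Rgt] at the outset, round the charge of the summer run, defined at two percent of the Sub turned into Prd
3. Sub in the dawn run at 51 min, as a share of the Sub charged

- Overall: Sub + Rgt -> Prd, with Cat as catalyst.
- Constant volume, constant temperature.
- Readings of a species count what is bound in complexes too.
- "The second partner" is Rgt.
- An order is taken over about fifteen percent of the charge, up and down.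

Summer's Sub lies at 68.8% of its charge at 36 min and at 67.8% at 51 min, a step within the scatter, so I read a stop with Sub still present. I take this stop as the end of Rgt, the limiting reagent here. Prd accounts for 32.2% of the Rgt charge in summer, so on that reading the other 67.8% has gone another way. Summer's readings give 0.475 as its split, the Prd made for each Rgt lost some other way up to the stop. It compares the two paths, so I ask what each setting does to it.

Sub first. Spring has 1.50 times summer's Sub and has made 1.47 times summer's Prd at 12 min, which reads as an order of 0.957. If the other path ignores Sub, spring's split should be 0.712, and its readings give 0.671.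

Rgt next. Winter has 0.600 of summer's Sub and Rgt, and its Prd at 12 min gives a total order of 1.25. That leaves 0.291 for Rgt. Winter's Sub is still falling at 51 min, so it offers no split.

Cat last. Dawn has 4.00 times summer's Cat. I take Prd to follow Cat in direct proportion and the other path to ignore it, so dawn's split is 1.90. With equal charges of Sub and Rgt, and a stop by 51 min, that leaves 34.5% of the Sub.

The forecast differs from my reckoning, with orders of 0.6 in Sub and 1 in Rgt and 28% of the Sub left in dawn, on the view that “the catalyst is dying, and faster at higher charges”.

The simulation gives orders of 1.1 in Sub and 0.13 in Rgt, and 36.9% of the Sub left in dawn.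

    Cat + Sub + Rgt → Prd + Cat (84.00 L² mol⁻² min⁻¹)
    Cat + Rgt ⇌ Cat.Rgt, settled at all times (37.60 L mol⁻¹)
    2 Rgt → X (0.6360 L mol⁻¹ min⁻¹)

In dawn, Sub lost over Sub left at 51 min is 1.71, against my reckoned split of 1.90. Sub stays behind in dawn because of the step from 2 Rgt to X. The dawn run without that step shows it: Sub left at 51 min falls from 36.9% to 9.74%, so Prd takes 90.3% of the Sub charge in that run.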